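**Strategy.** With the core numbered C1(OMe)–C2(OAc)–C3(OMe)=C4–C5(allyl)–C6(Me)–C7(Ar) and C8=O bridging C1 and C5, the route exploits the cyclopentanone ring C1–C7–C6–C5–C8. Its C8 ketone, C1 methoxy group and trans C7-aryl/C6-methyl pair are the mark of a Nazarov closure at C6–C7, the bond between the two β-carbons of a divinyl ketone. A chiral-Lewis-acid-triggered 4π-conrotatory cyclisation, intercepted by hydride from Et3SiH, forms this ring, the C6–C7 bond and both stereocentres in one operation. The precursor is the (1Z,4E)-α-methoxy dienone 7. The six-membered ring follows by C5 formylation/allylation, a cis-selective olefination and a lithium-chelated aldol closing C1–C2.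

Key step: step 4

Assumption: one enantiomer of the ligand 2,2′-(propane-2,2-diyl)bis(4-tert-butyl-4,5-dihydrooxazole) (t-Bu-box) is taken to induce the conrotation that gives (3S,4S)-9; that enantiomer is used in step 4.
Assumption: phosphonate 12 is taken as commercially available.
Remark: the six-membered ring can only close if C5 and the C2 carbonyl are cis on C3=C4; for a 2-methoxy-2-enoate this is the E descriptor (OMe outranks the carbonyl carbon), so step 8 uses a kinetically controlled, cis-selective olefination.
Remark: C1 of 9–18 is epimerisable and is drawn trans to the aryl group; its configuration is erased in step 11, where C1 becomes an enolate carbon.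

Step 1
Reactants: 1 3,4-dimethoxybenzaldehyde; 2 methyl methoxyacetate
Product: 3 methyl (2Z)-3-(3,4-dimethoxyphenyl)-2-methoxyprop-2-enoate
Conditions: NaOMe, MeOH, 0 °C to reflux
Reagents that add atoms: none
Why: Claisen–Schmidt-type aldol condensation of the ester enolate with the non-enolisable aldehyde, in which E1cB dehydration under equilibrating conditions should give the more stable Z isomer (aryl cis to OMe, trans to the ester).

Step 2
Reactants: 3 methyl (2Z)-3-(3,4-dimethoxyphenyl)-2-methoxyprop-2-enoate
Product: 4 (2Z)-3-(3,4-dimethoxyphenyl)-N,2-dimethoxy-N-methylprop-2-enamide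
Conditions: MeNH(OMe)·HCl, i-PrMgCl, THF, −20 to 0 °C
Reagents that add atoms: N,O-dimethylhydroxylamine hydrochloride, CNOC.Cl
Why: Weinreb amide formation by aminolysis of the ester with the chloromagnesium amide, which should leave the trisubstituted enol ether alkene and its Z geometry untouched.

Step 3
Reactants: 5 (E)-1-bromoprop-1-ene; 4 (2Z)-3-(3,4-dimethoxyphenyl)-N,2-dimethoxy-N-methylprop-2-enamide
Product: 7 (1Z,4E)-1-(3,4-dimethoxyphenyl)-2-methoxyhexa-1,4-dien-3-one, via (E)-prop-1-en-1-yllithium 6 (not isolated)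
Conditions: 5, t-BuLi (2 equiv), Et2O, −78 °C; then 4, THF, −78 to 0 °C; H2O
Reagents that add atoms: none
Why: Lithium–bromine exchange with retention of alkene geometry followed by the Weinreb ketone synthesis, which stops at the ketone stage and should deliver the cross-conjugated dienone with both alkene geometries intact.

Step 4
Reactants: 7 (1Z,4E)-1-(3,4-dimethoxyphenyl)-2-methoxyhexa-1,4-dien-3-one
Product: 9 (2S,3S,4S)-3-(3,4-dimethoxyphenyl)-2-methoxy-4-methylcyclopentan-1-one, via triethylsilyl enol ether 8 (not isolated)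
Conditions: Cu(OTf)2 (10 mol%), t-Bu-box (11 mol%, the antipode that furnishes (3S,4S)-9), Et3SiH (3 equiv), CH2Cl2, −20 °C to rt; then 1 M HCl, THF, rt
Reagents that add atoms: none
Why: Proposed new method: divalent copper bound by the bis(oxazoline) chelates the C8 carbonyl and the C1 methoxy oxygen of 7, which locks the aryl-vinyl arm s-trans and generates a 3-oxidopentadienyl cation that closes the five-membered ring by thermal 4π-conrotatory electrocyclisation (C6–C7 bond); Et3SiH then delivers hydride to the oxyallyl cation, expected at the unhindered C5 terminus remote from the metal, faster than a β-proton is lost, and the resulting enolate is silylated to 8 and hydrolysed to 9 (hydride at C1 would converge on the same ketone). The closest known reactions are the silane-interrupted (reductive) Nazarov cyclisation under achiral Lewis acids and the enantioselective Nazarov cyclisation of chelating dienones with chiral copper or scandium complexes, which have not been combined. C6 and C7 should come out trans because both β-substituents point outward in the (1Z,4E)-dienone and conrotation turns them to opposite faces. Their absolute configuration follows from the sense of conrotation, which the C2-symmetric ligand controls because the aryl-bearing terminus sits next to a tert-butyl group in the rigid five-membered chelate. C1 is set by protonation and equilibrates to the trans isomer. The step needs torquoselectivity and hydride capture in preference to elimination or to reduction of the uncyclised dienone, and the α-methoxy group secures both by providing the second binding point and by polarising the dienone so that cyclisation is fast under catalytic activation.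

Step 5
Reactants: 9 (2S,3S,4S)-3-(3,4-dimethoxyphenyl)-2-methoxy-4-methylcyclopentan-1-one
Product: 10 (2S,3S,4R,5Z)-3-(3,4-dimethoxyphenyl)-5-(hydroxymethylidene)-2-methoxy-4-methylcyclopentan-1-one
Conditions: NaH, HCO2Et, cat. EtOH, THF, 0 °C to rt; aq. HCl
Reagents that add atoms: ethyl formate, CCOC=O
Why: Crossed Claisen condensation (formylation) under thermodynamic control, in which only acylation at the C5 methylene gives an enolisable and therefore stabilised β-keto aldehyde, so the methoxy-bearing C1 should stay unsubstituted.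

Step 6
Reactants: 10 (2S,3S,4R,5Z)-3-(3,4-dimethoxyphenyl)-5-(hydroxymethylidene)-2-methoxy-4-methylcyclopentan-1-one
Product: 11 (1S,3S,4S,5R)-4-(3,4-dimethoxyphenyl)-3-methoxy-5-methyl-2-oxo-1-(prop-2-en-1-yl)cyclopentane-1-carbaldehyde
Conditions: Pd(PPh3)4 (5 mol%), allyl methyl carbonate, THF, rt
Reagents that add atoms: allyl methyl carbonate, C=CCOC(=O)OC
Why: Tsuji–Trost allylation of the stabilised α-formyl ketone enolate under neutral conditions, in which the π-allylpalladium electrophile should attack C5 on the face opposite the adjacent C6 methyl group and so set the quaternary centre with allyl trans and formyl cis to methyl.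

Step 7
Reactants: 12 methyl 2-(dimethoxyphosphoryl)-2-methoxyacetate
Product: 15 methyl 2-[bis(2,2,2-trifluoroethoxy)phosphoryl]-2-methoxyacetate, via bis(trimethylsilyl) phosphonate 13 (not isolated), via phosphonic dichloride 14 (not isolated)
Conditions: TMSBr, CH2Cl2, rt; (COCl)2, cat. DMF, CH2Cl2, rt; CF3CH2OH, Et3N, CH2Cl2, 0 °C
Reagents that add atoms: 2,2,2-trifluoroethanol, OCC(F)(F)F
Why: McKenna silyl-dealkylation of the dimethyl phosphonate, chlorination and alcoholysis is the standard entry to Still–Gennari-type bis(trifluoroethyl) phosphonates and should leave the carboxylic ester and the methyl ether intact.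

Step 8
Reactants: 11 (1S,3S,4S,5R)-4-(3,4-dimethoxyphenyl)-3-methoxy-5-methyl-2-oxo-1-(prop-2-en-1-yl)cyclopentane-1-carbaldehyde; 15 methyl 2-[bis(2,2,2-trifluoroethoxy)phosphoryl]-2-methoxyacetate
Product: 16 methyl (2E)-3-[(1S,3S,4S,5R)-4-(3,4-dimethoxyphenyl)-3-methoxy-5-methyl-2-oxo-1-(prop-2-en-1-yl)cyclopentyl]-2-methoxyprop-2-enoate
Conditions: 15, KN(SiMe3)2, 18-crown-6, THF, −78 °C; then 11, −78 to −40 °C
Reagents that add atoms: none
Why: Still–Gennari variant of the Horner–Wadsworth–Emmons olefination, in which fast irreversible collapse of the kinetically favoured adduct of the trifluoroethyl phosphonate should place the ester cis to the C5 substituent (the E descriptor here), as established for α-halo and α-alkyl reagents of this type, while the hindered ketone does not compete with the aldehyde.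

Step 9
Reactants: 16 methyl (2E)-3-[(1S,3S,4S,5R)-4-(3,4-dimethoxyphenyl)-3-methoxy-5-methyl-2-oxo-1-(prop-2-en-1-yl)cyclopentyl]-2-methoxyprop-2-enoate
Product: 17 (2E)-3-[(1S,3S,4S,5R)-4-(3,4-dimethoxyphenyl)-2-hydroxy-3-methoxy-5-methyl-1-(prop-2-en-1-yl)cyclopentyl]-2-methoxyprop-2-en-1-ol (both epimers at the carbinol carbon C8)
Conditions: i-Bu2AlH (5 equiv), CH2Cl2, −78 to 0 °C; aq. potassium sodium tartrate
Reagents that add atoms: none
Why: 1,2-Hydride reduction of the enoate to the allylic alcohol, in which the C8 ketone is knowingly reduced as well (it is re-oxidised in step 10) and the acid-sensitive enol ether should survive the neutral tartrate work-up.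

Step 10
Reactants: 17 (2E)-3-[(1S,3S,4S,5R)-4-(3,4-dimethoxyphenyl)-2-hydroxy-3-methoxy-5-methyl-1-(prop-2-en-1-yl)cyclopentyl]-2-methoxyprop-2-en-1-ol
Product: 18 (2E)-3-[(1S,3S,4S,5R)-4-(3,4-dimethoxyphenyl)-3-methoxy-5-methyl-2-oxo-1-(prop-2-en-1-yl)cyclopentyl]-2-methoxyprop-2-enal
Conditions: Dess–Martin periodinane (3 equiv), NaHCO3, CH2Cl2, 0 °C to rt
Reagents that add atoms: none
Why: Dess–Martin oxidation of both alcohols under buffered non-acidic conditions should return the C8 ketone and give the enal without isomerising the E alkene or hydrolysing the enol ether.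

Step 11
Reactants: 18 (2E)-3-[(1S,3S,4S,5R)-4-(3,4-dimethoxyphenyl)-3-methoxy-5-methyl-2-oxo-1-(prop-2-en-1-yl)cyclopentyl]-2-methoxyprop-2-enal
Product: 20 (1S,2S,5S,6R,7S)-7-(3,4-dimethoxyphenyl)-1,3-dimethoxy-6-methyl-8-oxo-5-(prop-2-en-1-yl)bicyclo[3.2.1]oct-3-en-2-yl acetate, via lithium aldolate 19 (not isolated)
Conditions: LiN(SiMe3)2 (1.1 equiv), THF, −78 °C; then Ac2O, −78 to 0 °C
Reagents that add atoms: acetic anhydride, CC(=O)OC(C)=O
Why: Intramolecular aldol addition (6-enolendo-exo-trig) of the lithium enolate of the C8 ketone, which can form only toward C1, to the non-enolisable enal, in which the tether on the upper face of C5 forces the C1–C2 bond cis to the C3–C4 bridge (C1), lithium bridging the enolate and aldehyde oxygens should place the C2 oxygen on the side of the C8 carbonyl (C2), and in situ acetylation traps the aldolate before retro-aldol opening.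

**Compound list**

1 | 3,4-dimethoxybenzaldehyde | COc1ccc(C=O)cc1OC | starting material
2 | methyl methoxyacetate | COCC(=O)OC | starting material
3 | methyl (2Z)-3-(3,4-dimethoxyphenyl)-2-methoxyprop-2-enoate | COC(=O)/C(OC)=C/c1ccc(OC)c(OC)c1 | intermediate
4 | (2Z)-3-(3,4-dimethoxyphenyl)-N,2-dimethoxy-N-methylprop-2-enamide | CON(C)C(=O)/C(OC)=C/c1ccc(OC)c(OC)c1 | intermediate
5 | (E)-1-bromoprop-1-ene | C/C=C/Br | starting material
6 | (E)-prop-1-en-1-yllithium | C/C=C/[Li] | intermediate
7 | (1Z,4E)-1-(3,4-dimethoxyphenyl)-2-methoxyhexa-1,4-dien-3-one | COc1ccc(/C=C(OC)/C(=O)/C=C/C)cc1OC | intermediate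
8 | triethyl{[(3S,4S)-3-(3,4-dimethoxyphenyl)-2-methoxy-4-methylcyclopent-1-en-1-yl]oxy}silane | C1C(O[Si](CC)(CC)CC)=C(OC)[C@H](c2ccc(OC)c(OC)c2)[C@H]1C | intermediate
9 | (2S,3S,4S)-3-(3,4-dimethoxyphenyl)-2-methoxy-4-methylcyclopentan-1-one (all-trans) | C1C(=O)[C@@H](OC)[C@H](c2ccc(OC)c(OC)c2)[C@H]1C | intermediate
10 | (2S,3S,4R,5Z)-3-(3,4-dimethoxyphenyl)-5-(hydroxymethylidene)-2-methoxy-4-methylcyclopentan-1-one | O/C=C1\C(=O)[C@@H](OC)[C@H](c2ccc(OC)c(OC)c2)[C@H]1C | intermediate
11 | (1S,3S,4S,5R)-4-(3,4-dimethoxyphenyl)-3-methoxy-5-methyl-2-oxo-1-(prop-2-en-1-yl)cyclopentane-1-carbaldehyde (allyl trans, formyl cis to methyl) | C=CC[C@]1(C=O)C(=O)[C@@H](OC)[C@H](c2ccc(OC)c(OC)c2)[C@H]1C | intermediate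
12 | methyl 2-(dimethoxyphosphoryl)-2-methoxyacetate | COC(=O)C(OC)P(=O)(OC)OC | starting material
13 | methyl 2-{bis[(trimethylsilyl)oxy]phosphoryl}-2-methoxyacetate | COC(=O)C(OC)P(=O)(O[Si](C)(C)C)O[Si](C)(C)C | intermediate
14 | methyl 2-(dichlorophosphoryl)-2-methoxyacetate | COC(=O)C(OC)P(=O)(Cl)Cl | intermediate
15 | methyl 2-[bis(2,2,2-trifluoroethoxy)phosphoryl]-2-methoxyacetate | COC(=O)C(OC)P(=O)(OCC(F)(F)F)OCC(F)(F)F | intermediate
16 | methyl (2E)-3-[(1S,3S,4S,5R)-4-(3,4-dimethoxyphenyl)-3-methoxy-5-methyl-2-oxo-1-(prop-2-en-1-yl)cyclopentyl]-2-methoxyprop-2-enoate (ester cis to the ring carbon) | C=CC[C@]1(/C=C(/OC)C(=O)OC)C(=O)[C@@H](OC)[C@H](c2ccc(OC)c(OC)c2)[C@H]1C | intermediate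
17 | (2E)-3-[(1S,3S,4S,5R)-4-(3,4-dimethoxyphenyl)-2-hydroxy-3-methoxy-5-methyl-1-(prop-2-en-1-yl)cyclopentyl]-2-methoxyprop-2-en-1-ol (carbinol carbon C8 as epimer mixture) | C=CC[C@]1(/C=C(/OC)CO)C(O)[C@@H](OC)[C@H](c2ccc(OC)c(OC)c2)[C@H]1C | intermediate
18 | (2E)-3-[(1S,3S,4S,5R)-4-(3,4-dimethoxyphenyl)-3-methoxy-5-methyl-2-oxo-1-(prop-2-en-1-yl)cyclopentyl]-2-methoxyprop-2-enal | C=CC[C@]1(/C=C(/OC)C=O)C(=O)[C@@H](OC)[C@H](c2ccc(OC)c(OC)c2)[C@H]1C | intermediate
19 | lithium (1S,2S,5S,6R,7S)-7-(3,4-dimethoxyphenyl)-1,3-dimethoxy-6-methyl-8-oxo-5-(prop-2-en-1-yl)bicyclo[3.2.1]oct-3-en-2-olate | C=CC[C@]12C=C(OC)[C@H](O[Li])[C@](OC)(C1=O)[C@H](c1ccc(OC)c(OC)c1)[C@H]2C | intermediate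
20 | (1S,2S,5S,6R,7S)-7-(3,4-dimethoxyphenyl)-1,3-dimethoxy-6-methyl-8-oxo-5-(prop-2-en-1-yl)bicyclo[3.2.1]oct-3-en-2-yl acetate (CNP0221003.1) | C=CC[C@]12C=C(OC)[C@H](OC(C)=O)[C@](OC)(C1=O)[C@H](c1ccc(OC)c(OC)c1)[C@H]2C | target

**Step count.** Total: 11 steps (ten on the main line plus the reagent preparation, step 7). Longest linear sequence: 10 steps (steps 1–6 and 8–11, from 1).

**Steps most likely to fail**

First, step 4, the only step beyond known chemistry. Enantiocontrol may be eroded by a racemic background cyclisation promoted by the silyl triflate formed after hydride transfer. The silane may also reduce the divalent copper catalyst, or the oxyallyl cation may lose a proton before hydride arrives. The fallback uses known chemistry and sets out from 7. The reductive Nazarov cyclisation is run with an achiral promoter (BF3·OEt2, Et3SiH, CH2Cl2, −78 °C to rt, acidic work-up). This should give the all-trans ketone as the racemate, that is 9 together with its mirror image (2R,3R,4R)-3-(3,4-dimethoxyphenyl)-2-methoxy-4-methylcyclopentan-1-one F1. The enantiomers are separated by preparative SFC on a chiral stationary phase, and the route is rejoined at 9.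

Second, step 8. The kinetic preference for the ester cis to the crowded C5 substituent may be insufficient, so that the ester ends up trans and the ring cannot close. The adduct may also fragment by retro-Claisen loss of the formyl group instead of eliminating phosphate. The fallback sets out from 11, which is olefinated under thermodynamic control with commercial 12 (NaH, THF, 0 °C). This should give mainly methyl (2Z)-3-[(1S,3S,4S,5R)-4-(3,4-dimethoxyphenyl)-3-methoxy-5-methyl-2-oxo-1-(prop-2-en-1-yl)cyclopentyl]-2-methoxyprop-2-enoate F2. F2 is then subjected to triplet-sensitised E/Z photoisomerisation (xanthone, MeCN, 350 nm). The planar, conjugated Z isomer is the better energy acceptor, while the twisted E isomer should accumulate. Ester 16 is separated, F2 is recycled, and the route is rejoined at 16.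

Third, step 11. The amide base may add to the aldehyde instead of deprotonating the hindered C1–H. The strained aldolate may reopen by retro-aldol before it is acetylated, or uncyclised enolate may be acetylated on oxygen. The fallback sets out from 18 and replaces the lithium enolate by a Mukaiyama aldol. Soft enolisation (TMSOTf, Et3N, CH2Cl2, 0 °C) gives (2E)-3-[(1S,4S,5R)-4-(3,4-dimethoxyphenyl)-3-methoxy-5-methyl-1-(prop-2-en-1-yl)-2-[(trimethylsilyl)oxy]cyclopent-2-en-1-yl]-2-methoxyprop-2-enal F3. F3 is cyclised with MgBr2·OEt2 in CH2Cl2 at −78 °C, where the C6–C7 bridge blocks the lower face of C2. This should give (1S,2S,5S,6R,7S)-7-(3,4-dimethoxyphenyl)-2-hydroxy-1,3-dimethoxy-6-methyl-5-(prop-2-en-1-yl)bicyclo[3.2.1]oct-3-en-8-one F4 (target numbering). Acetylation (Ac2O, DMAP, pyridine, 0 °C) then gives 20.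

**Further compounds**

F1 | step 4 | (2R,3R,4R)-3-(3,4-dimethoxyphenyl)-2-methoxy-4-methylcyclopentan-1-one | C1C(=O)[C@H](OC)[C@@H](c2ccc(OC)c(OC)c2)[C@@H]1C
F2 | step 8 | methyl (2Z)-3-[(1S,3S,4S,5R)-4-(3,4-dimethoxyphenyl)-3-methoxy-5-methyl-2-oxo-1-(prop-2-en-1-yl)cyclopentyl]-2-methoxyprop-2-enoate | C=CC[C@]1(/C=C(\OC)C(=O)OC)C(=O)[C@@H](OC)[C@H](c2ccc(OC)c(OC)c2)[C@H]1C
F3 | step 11 | (2E)-3-[(1S,4S,5R)-4-(3,4-dimethoxyphenyl)-3-methoxy-5-methyl-1-(prop-2-en-1-yl)-2-[(trimethylsilyl)oxy]cyclopent-2-en-1-yl]-2-methoxyprop-2-enal | C=CC[C@]1(/C=C(/OC)C=O)C(O[Si](C)(C)C)=C(OC)[C@H](c2ccc(OC)c(OC)c2)[C@H]1C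
F4 | step 11 | (1S,2S,5S,6R,7S)-7-(3,4-dimethoxyphenyl)-2-hydroxy-1,3-dimethoxy-6-methyl-5-(prop-2-en-1-yl)bicyclo[3.2.1]oct-3-en-8-one | C=CC[C@]12C=C(OC)[C@H](O)[C@](OC)(C1=O)[C@H](c1ccc(OC)c(OC)c1)[C@H]2C
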